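The numbers of this flask are those of an exercise; the flask was simulated.

If starting material makes ring and, on meeting ring, also consumes it, both rates carry c(starting material), so c(starting material) cancels from their ratio, and this flask can be reckoned on that ratio.

solid substrate 0.70 M; time 3.0 h

    2 starting material → open dimer (k1 = 0.74 M⁻¹ min⁻¹)
    solid substrate ⇌ starting material, rate k2*(cs2 - [starting material]) while solid is left; crystals form when [starting material] > cs2 (cs2 = 0.051 M, k2 = 2.8 min⁻¹)
    starting material + ring → side product (k3 = 0.32 M⁻¹ min⁻¹)
    starting material → ring (k4 = 0.26 min⁻¹)

* which holds at 3.0 h: what has brought the reaction to rest, or that it has not come to rest (for what has run out or reacted, a solid counts together with what of it has only dissolved) (forward and back rates have come level / all of the solid substrate has reacted / it is still moving)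
* how much ring there is at 3.0 h, in percent of the solid substrate charged

- a species is counted by the solid substrate in it: one open dimer or side product counts as two
- for a step with 2 of a species take k times the square, and two of it per event
- given per volume of solution although it is solid: solid substrate
- at the start none of the solid substrate is in solution
- what has only dissolved of solid substrate counts as not reacted
- the reaction counts as stopped when no species that holds the solid substrate changes by six tenths of a point or more over the second half of the time
- run time (flask): 3.0 h

Reckoned by hand, the ring constant over the side-product constant gives 0.812 M, the ring ceiling, the ring level at which ring is used up as fast as it is made. With c(starting material) taken at the solubility, ring at first forms at 0.0133 M min⁻¹. Open dimer adds to the spending of starting material: its spending over that of ring formation is d = 0.290, which leaves 0.775 of a ring per starting material spent. Ring's own build-up multiplies the net rate by 1 − c(ring)/ceiling, which equals exp(−u), where u is the side-product constant times the time integral of c(starting material). Taking the loss of ring as a correction to the spending gives: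

charge/ceiling = 0.862 = (1 + d)·u + u·u/2, so u = 0.550

c(ring) = ceiling·(1 − exp(−u)) = 0.344 M, or 49.1 % of the charge

The last slowing factor is 0.577. That exposure takes about 33.7 min at the solubility, less than the 3.0 h allowed, so the charge of 0.70 M should have reacted before the reading.

The forecast says all of the solid substrate has reacted and puts ring at 51 %, since “Ring forms at first-order pace but is increasingly eaten by the side reaction”; its ring figure stands above my own.

For this flask the simulation gives all of the solid substrate has reacted, with solid substrate at 0 %, and ring at 51.0 %. The forecast's ring figure would stand 5 points out at a charge of 0.524 M or 0.918 M, or at a reading at 0.591 h.

The neighbour flask with 2.8 M of solid substrate, all else held, takes the same reckoning: charge over ceiling is 3.45, so u = 1.63, and ring comes to 0.654 M, or 23.4 % of its charge, with a last slowing factor of 0.196 against 0.577 in the first flask. The simulated neighbour flask holds 24.7 % of its charge as ring, which is 0.692 M, less than the ceiling of 0.812 M.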